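Ring C is closed last by annulating the intact A ring, as an aryne, onto an enantiopure three-carbon unit. The route rests on cutting the aryl ether bond O1–C8a and the aryl ketone bond C4–C4a. In one operation fluoride unmasks a β-alkoxy ester from its silyl ether and a 3-(methoxymethoxy)-4-prenyl-5-methoxybenzyne from its o-silyl triflate; the alkoxide adds to C8a and the C4a anion acylates on the ester, giving the chromanone. The step exploits the ortho relationship of O1 and C4 on ring A and the C5 oxygen next to C4a, which directs the addition. C2 is set beforehand by asymmetric hydrogenation.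

Key step: step 9

Remark: flavanone numbering (O1, C2, C3, C4, C4a, C5–C8, C8a) is used for ring positions in all intermediates; the target stereocentre C2 is (S); prenyl = 3-methylbut-2-en-1-yl, MOM = methoxymethyl.

Step 1
Reactants: 1 3-methoxyphenol
Product: 2 1-methoxy-3-(methoxymethoxy)benzene
Conditions: MOMCl, i-Pr2NEt, CH2Cl2, 0 °C → rt
Reagents that add atoms: chloromethyl methyl ether COCCl
Why: Williamson-type O-alkylation of the phenol with an α-chloro ether; the MOM ether later serves as the stronger ortho-directing group and as the protecting group of the C5 oxygen.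

Step 2
Reactants: 2 1-methoxy-3-(methoxymethoxy)benzene; 3 prenyl bromide
Product: 5 1-methoxy-3-(methoxymethoxy)-2-(3-methylbut-2-en-1-yl)benzene, via aryllithium 4 (not isolated)
Conditions: n-BuLi, THF, 0 °C → rt; then CuI (10 mol %), 3, −78 °C → rt
Reagents that add atoms: none
Why: Directed ortho-metalation at the ring position flanked by OMe and OMOM (cooperative direction), followed by copper-catalysed SN2 allylation, in which copper suppresses SN2′ attack.

Step 3
Reactants: 5 1-methoxy-3-(methoxymethoxy)-2-(3-methylbut-2-en-1-yl)benzene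
Product: 8 4-methoxy-2-(methoxymethoxy)-3-(3-methylbut-2-en-1-yl)phenol, via aryllithium 6 (not isolated), via arylboronate 7 (not isolated)
Conditions: n-BuLi, TMEDA, THF, −20 → 0 °C; B(OMe)3, −78 °C → rt; then 30% H2O2, aq. NaOH, 0 °C
Reagents that add atoms: hydrogen peroxide OO; trimethyl borate COB(OC)OC (its boron stays only in intermediate 7)
Why: Directed ortho-metalation, in which the chelating OMOM group outranks OMe so that kinetic lithiation should occur at its free ortho position (C4a), followed by borylation and boronate oxidation with C-to-O migration.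

Step 4
Reactants: 8 4-methoxy-2-(methoxymethoxy)-3-(3-methylbut-2-en-1-yl)phenol
Product: 9 4-methoxy-2-(methoxymethoxy)-3-(3-methylbut-2-en-1-yl)phenyl N-isopropylcarbamate
Conditions: i-PrNCO, Et3N (cat.), CH2Cl2, rt
Reagents that add atoms: isopropyl isocyanate CC(C)N=C=O
Why: Base-catalysed addition of the phenol to the isocyanate gives the secondary O-aryl carbamate, the directing group for the next metalation and one that can be removed later without strong nucleophiles.

Step 5
Reactants: 9 4-methoxy-2-(methoxymethoxy)-3-(3-methylbut-2-en-1-yl)phenyl N-isopropylcarbamate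
Product: 13 4-methoxy-2-(methoxymethoxy)-3-(3-methylbut-2-en-1-yl)-6-(trimethylsilyl)phenyl N-isopropylcarbamate, via N-silyl carbamate 10 (not isolated), via aryllithium 11 (not isolated), via C-silyl N-silyl carbamate 12 (not isolated)
Conditions: TBSOTf, TMEDA, Et2O, 0 °C → rt; n-BuLi, TMEDA, −78 °C; TMSCl, −78 °C → rt; brief cold aq. NaHSO4 work-up
Reagents that add atoms: chlorotrimethylsilane C[Si](C)(C)Cl; tert-butyldimethylsilyl triflate CC(C)(C)[Si](C)(C)OS(=O)(=O)C(F)(F)F (its silicon stays only in intermediates 10 to 12)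
Why: In situ N-silylation masks the N–H, the O-carbamate then directs ortho-lithiation (directed ortho-metalation) to its only free ortho position C8a, TMSCl traps the aryllithium, and work-up hydrolyses the N–Si bond.

Step 6
Reactants: 13 4-methoxy-2-(methoxymethoxy)-3-(3-methylbut-2-en-1-yl)-6-(trimethylsilyl)phenyl N-isopropylcarbamate
Product: 15 4-methoxy-2-(methoxymethoxy)-3-(3-methylbut-2-en-1-yl)-6-(trimethylsilyl)phenyl trifluoromethanesulfonate, via silylphenol 14 (not isolated)
Conditions: DBU, Et2NH, MeCN, 40 °C; then PhNTf2, rt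
Reagents that add atoms: N-phenylbis(trifluoromethanesulfonimide) O=S(=O)(N(c1ccccc1)S(=O)(=O)C(F)(F)F)C(F)(F)F
Why: The amidine base triggers E1cB loss of isopropyl isocyanate (trapped by Et2NH as a urea), and the phenoxide is triflated in the same pot to give the o-silylaryl triflate aryne precursor.

Step 7
Reactants: 16 ethyl 3-oxo-3-(3,4,5-trimethoxyphenyl)propanoate
Product: 17 ethyl (3S)-3-hydroxy-3-(3,4,5-trimethoxyphenyl)propanoate
Conditions: RuCl2[(R)-BINAP](dmf)n (1 mol %), H2 (50 bar), EtOH, 50 °C
Reagents that add atoms: none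
Why: Noyori asymmetric hydrogenation of a β-keto ester: chelation of the keto and ester oxygens to Ru within the (R)-diphosphine pocket fixes the face of hydride delivery, which for aryl β-keto esters corresponds to the (S)-carbinol, the future C2.

Step 8
Reactants: 17 ethyl (3S)-3-hydroxy-3-(3,4,5-trimethoxyphenyl)propanoate
Product: 18 ethyl (3S)-3-(3,4,5-trimethoxyphenyl)-3-(trimethylsilyloxy)propanoate
Conditions: TMSCl, Et3N, CH2Cl2, 0 °C; non-aqueous work-up, used directly
Reagents that add atoms: chlorotrimethylsilane C[Si](C)(C)Cl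
Why: Silyl ether formation masks the O–H so that fluoride later releases a proton-free alkoxide; the stereocentre is not involved.

Step 9
Reactants: 15 4-methoxy-2-(methoxymethoxy)-3-(3-methylbut-2-en-1-yl)-6-(trimethylsilyl)phenyl trifluoromethanesulfonate; 18 ethyl (3S)-3-(3,4,5-trimethoxyphenyl)-3-(trimethylsilyloxy)propanoate
Product: 21 (2S)-7-methoxy-5-(methoxymethoxy)-6-(3-methylbut-2-en-1-yl)-2-(3,4,5-trimethoxyphenyl)chroman-4-one, via aryne 19 (not isolated), via alkoxide 20 (not isolated)
Conditions: tetrabutylammonium difluorotriphenylsilicate (TBAT, 1.3 equiv, slow addition), 15 (1.3 equiv), THF, −20 → 0 °C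
Reagents that add atoms: none
Why: Proposed new method: fluoride cleaves the O–SiMe3 bond of 18 to the proton-free alkoxide 20 and triggers 1,2-elimination of 15 to aryne 19; 20 adds through oxygen to C8a, the C4a aryl anion so formed attacks the ethyl ester, and the expelled ethoxide is silylated by a further SiMe3 group, which carries a chain and leaves the medium close to neutral. The closest known reaction types are the fluoride-mediated annulation of arynes with 2-hydroxybenzoates to xanthones (nucleophilic addition, then intramolecular acyl substitution) and the Parham cyclisation of 3-(2-lithioaryloxy)propanoic acid derivatives to chroman-4-ones; the use of an aliphatic β-silyloxy ester as the O/acyl partner is the new element. Ring C closes by 6-exo-trig attack of the aryl anion on the ester carbonyl and collapse of the tetrahedral intermediate. No stereocentre is formed: C2 is carried from step 7 and none of its bonds is broken, so its (S) configuration should be retained. The step needs O-attack at C8a and not at C4a, which the inductively withdrawing C5–OMOM group next to C4a secures by polarising the aryne so that negative charge develops ortho to it, as in 3-alkoxyarynes generally. It also needs acylation to outrun protonation of the aryl anion, which the silyl ether secures because no O–H or H–F is present in the flask.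

Step 10
Reactants: 21 (2S)-7-methoxy-5-(methoxymethoxy)-6-(3-methylbut-2-en-1-yl)-2-(3,4,5-trimethoxyphenyl)chroman-4-one
Product: 22 artoflavanone, (2S)-5-hydroxy-7-methoxy-6-(3-methylbut-2-en-1-yl)-2-(3,4,5-trimethoxyphenyl)chroman-4-one
Conditions: 3 M aq. HCl, MeOH, rt
Reagents that add atoms: none
Why: Acid-catalysed acetal exchange (MOM cleavage) is fast for the peri-carbonyl ether and mild enough to leave the prenyl alkene, the methyl ethers and the C2 stereocentre untouched.

Compound list

1 | 3-methoxyphenol | COc1cccc(O)c1 | starting material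
2 | 1-methoxy-3-(methoxymethoxy)benzene | COCOc1cccc(OC)c1 | intermediate
3 | prenyl bromide (1-bromo-3-methylbut-2-ene) | CC(C)=CCBr | starting material
4 | [2-methoxy-6-(methoxymethoxy)phenyl]lithium | [Li]c1c(OC)cccc1OCOC | intermediate (not isolated)
5 | 1-methoxy-3-(methoxymethoxy)-2-(3-methylbut-2-en-1-yl)benzene | COCOc1cccc(OC)c1CC=C(C)C | intermediate
6 | [4-methoxy-2-(methoxymethoxy)-3-(3-methylbut-2-en-1-yl)phenyl]lithium | [Li]c1ccc(OC)c(CC=C(C)C)c1OCOC | intermediate (not isolated)
7 | dimethyl [4-methoxy-2-(methoxymethoxy)-3-(3-methylbut-2-en-1-yl)phenyl]boronate | COB(OC)c1ccc(OC)c(CC=C(C)C)c1OCOC | intermediate (not isolated)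
8 | 4-methoxy-2-(methoxymethoxy)-3-(3-methylbut-2-en-1-yl)phenol | COCOc1c(O)ccc(OC)c1CC=C(C)C | intermediate
9 | 4-methoxy-2-(methoxymethoxy)-3-(3-methylbut-2-en-1-yl)phenyl N-isopropylcarbamate | COCOc1c(OC(=O)NC(C)C)ccc(OC)c1CC=C(C)C | intermediate
10 | 4-methoxy-2-(methoxymethoxy)-3-(3-methylbut-2-en-1-yl)phenyl N-(tert-butyldimethylsilyl)-N-isopropylcarbamate | COCOc1c(OC(=O)N(C(C)C)[Si](C)(C)C(C)(C)C)ccc(OC)c1CC=C(C)C | intermediate (not isolated)
11 | 6-lithio derivative of 10 | COCOc1c(OC(=O)N(C(C)C)[Si](C)(C)C(C)(C)C)c([Li])cc(OC)c1CC=C(C)C | intermediate (not isolated)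
12 | 6-(trimethylsilyl) derivative of 10 | COCOc1c(OC(=O)N(C(C)C)[Si](C)(C)C(C)(C)C)c([Si](C)(C)C)cc(OC)c1CC=C(C)C | intermediate (not isolated)
13 | 4-methoxy-2-(methoxymethoxy)-3-(3-methylbut-2-en-1-yl)-6-(trimethylsilyl)phenyl N-isopropylcarbamate | COCOc1c(OC(=O)NC(C)C)c([Si](C)(C)C)cc(OC)c1CC=C(C)C | intermediate
14 | 4-methoxy-2-(methoxymethoxy)-3-(3-methylbut-2-en-1-yl)-6-(trimethylsilyl)phenol (present as its amidinium phenoxide) | COCOc1c(O)c([Si](C)(C)C)cc(OC)c1CC=C(C)C | intermediate (not isolated)
15 | 4-methoxy-2-(methoxymethoxy)-3-(3-methylbut-2-en-1-yl)-6-(trimethylsilyl)phenyl trifluoromethanesulfonate | COCOc1c(OS(=O)(=O)C(F)(F)F)c([Si](C)(C)C)cc(OC)c1CC=C(C)C | intermediate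
16 | ethyl 3-oxo-3-(3,4,5-trimethoxyphenyl)propanoate | CCOC(=O)CC(=O)c1cc(OC)c(OC)c(OC)c1 | starting material
17 | ethyl (3S)-3-hydroxy-3-(3,4,5-trimethoxyphenyl)propanoate | CCOC(=O)C[C@H](O)c1cc(OC)c(OC)c(OC)c1 | intermediate
18 | ethyl (3S)-3-(3,4,5-trimethoxyphenyl)-3-(trimethylsilyloxy)propanoate | CCOC(=O)C[C@H](O[Si](C)(C)C)c1cc(OC)c(OC)c(OC)c1 | intermediate
19 | 5-methoxy-3-(methoxymethoxy)-4-(3-methylbut-2-en-1-yl)-1,2-didehydrobenzene (aryne across C4a/C8a) | COCOC1=C(CC=C(C)C)C(OC)=CC#C1 | intermediate (not isolated)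
20 | tetrabutylammonium (1S)-3-ethoxy-3-oxo-1-(3,4,5-trimethoxyphenyl)propan-1-olate | CCOC(=O)C[C@H]([O-])c1cc(OC)c(OC)c(OC)c1.CCCC[N+](CCCC)(CCCC)CCCC | intermediate (not isolated)
21 | (2S)-7-methoxy-5-(methoxymethoxy)-6-(3-methylbut-2-en-1-yl)-2-(3,4,5-trimethoxyphenyl)chroman-4-one | COc1cc2c(c(OCOC)c1CC=C(C)C)C(=O)C[C@@H](c1cc(OC)c(OC)c(OC)c1)O2 | intermediate
22 | artoflavanone, (2S)-5-hydroxy-7-methoxy-6-(3-methylbut-2-en-1-yl)-2-(3,4,5-trimethoxyphenyl)chroman-4-one | COc1cc2c(c(O)c1CC=C(C)C)C(=O)C[C@@H](c1cc(OC)c(OC)c(OC)c1)O2 | target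

Total step count: 10. Longest linear sequence: 8 steps (steps 1 to 6, then 9 and 10); steps 7 and 8 form the second branch.

Steps most likely to fail

Step 9 (proposed new method). Three processes may interfere:
- protonation or internal proton transfer (from the ester α-CH2) at the C4a aryl anion before it acylates, which leaves an open aryl ether or leads to β-elimination;
- retro-aldol fragmentation of the liberated alkoxide;
- base-mediated opening and re-closure of ring C, which erodes the configuration at C2.

The fallback uses known chemistry, sets out from 15 and comes back at 21. Aryne 19 is generated from 15 with CsF in THF at 100–125 °C in a sealed vessel in the presence of commercial (E)-3,4,5-trimethoxycinnamic acid. Carboxylate addition and acyl transfer to the aryl anion (the known C–O insertion of carboxylic acids into arynes, with the same regiochemistry) should give (E)-1-[2-hydroxy-4-methoxy-6-(methoxymethoxy)-5-prenylphenyl]-3-(3,4,5-trimethoxyphenyl)prop-2-en-1-one F1. This should close under the basic conditions by oxa-Michael addition to racemic 7-methoxy-5-(methoxymethoxy)-6-prenyl-2-(3,4,5-trimethoxyphenyl)chroman-4-one F2. Kinetic resolution of F2 by asymmetric transfer hydrogenation (Cp*RhCl[(R,R)-TsDPEN], HCO2H/Et3N, EtOAc, rt) is then applied. By the aryl ketone model it should reduce the (2R)-enantiomer to the cis-alcohol (2R,4R)-7-methoxy-5-(methoxymethoxy)-6-prenyl-2-(3,4,5-trimethoxyphenyl)chroman-4-ol F3 and leave the (2S)-ketone, which is 21, to be separated by chromatography. Steps 7 and 8 are then not needed.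

Step 3. Deprotonation may occur at the benzylic and allylic CH2 of the prenyl group, or ortho to OMe instead of ortho to OMOM, so that the oxygen is not introduced at C4a. The fallback sets out from 1 and comes back at 8; it places the oxygen first and the prenyl group last, so that no prenyl-bearing ring is lithiated.
- Magnesium-mediated ortho-formylation of 1 (MgCl2, Et3N, paraformaldehyde, MeCN, reflux) should give 2-hydroxy-4-methoxybenzaldehyde F4.
- MOMCl/i-Pr2NEt gives 4-methoxy-2-(methoxymethoxy)benzaldehyde F5.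
- Baeyer–Villiger oxidation (mCPBA, NaHCO3, CH2Cl2) gives 4-methoxy-2-(methoxymethoxy)phenyl formate F6, and methanolysis (K2CO3, MeOH) gives 4-methoxy-2-(methoxymethoxy)phenol F7.
- TIPSCl/imidazole gives [4-methoxy-2-(methoxymethoxy)phenoxy]triisopropylsilane F8.
- n-BuLi/TMEDA should lithiate the one position flanked by OMOM and OMe to give [6-methoxy-2-(methoxymethoxy)-3-(triisopropylsilyloxy)phenyl]lithium F9.
- CuI (cat.) and 3 give [4-methoxy-2-(methoxymethoxy)-3-prenylphenoxy]triisopropylsilane F10, and TBAF in THF releases 8.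

Step 5. The MOM acetal may exchange with the silyl triflate, metalation may occur on the prenyl side chain, or ortho-silylation may stay incomplete. The fallback sets out from 8 and comes back at 15; it replaces the carbamate-directed metalation by halogenation and a retro-Brook silyl shift.
- Amine-catalysed ortho-bromination of 8 (NBS, i-Pr2NH cat., CH2Cl2, −78 °C) should give 6-bromo-4-methoxy-2-(methoxymethoxy)-3-prenylphenol F11, since C8a is the only free position ortho to the hydroxyl.
- Hexamethyldisilazane (70 °C) gives [6-bromo-4-methoxy-2-(methoxymethoxy)-3-prenylphenoxy]trimethylsilane F12.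
- n-BuLi (THF, −100 → −78 °C) effects bromine–lithium exchange and 1,3-O-to-C silyl migration to the lithium salt of 14, which is triflated in the same flask with Tf2O to give 15.

Further compounds

F1 | step 9 | (E)-1-[2-hydroxy-4-methoxy-6-(methoxymethoxy)-5-(3-methylbut-2-en-1-yl)phenyl]-3-(3,4,5-trimethoxyphenyl)prop-2-en-1-one | COc1cc(O)c(C(=O)/C=C/c2cc(OC)c(OC)c(OC)c2)c(OCOC)c1CC=C(C)C
F2 | step 9 | racemic 7-methoxy-5-(methoxymethoxy)-6-(3-methylbut-2-en-1-yl)-2-(3,4,5-trimethoxyphenyl)chroman-4-one | COc1cc2c(c(OCOC)c1CC=C(C)C)C(=O)CC(c1cc(OC)c(OC)c(OC)c1)O2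
F3 | step 9 | (2R,4R)-7-methoxy-5-(methoxymethoxy)-6-(3-methylbut-2-en-1-yl)-2-(3,4,5-trimethoxyphenyl)chroman-4-ol | COc1cc2c(c(OCOC)c1CC=C(C)C)[C@H](O)C[C@H](c1cc(OC)c(OC)c(OC)c1)O2
F4 | step 3 | 2-hydroxy-4-methoxybenzaldehyde | COc1ccc(C=O)c(O)c1
F5 | step 3 | 4-methoxy-2-(methoxymethoxy)benzaldehyde | COCOc1cc(OC)ccc1C=O
F6 | step 3 | 4-methoxy-2-(methoxymethoxy)phenyl formate | COCOc1cc(OC)ccc1OC=O
F7 | step 3 | 4-methoxy-2-(methoxymethoxy)phenol | COCOc1cc(OC)ccc1O
F8 | step 3 | [4-methoxy-2-(methoxymethoxy)phenoxy]triisopropylsilane | COCOc1cc(OC)ccc1O[Si](C(C)C)(C(C)C)C(C)C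
F9 | step 3 | [6-methoxy-2-(methoxymethoxy)-3-(triisopropylsilyloxy)phenyl]lithium | [Li]c1c(OC)ccc(O[Si](C(C)C)(C(C)C)C(C)C)c1OCOC
F10 | step 3 | [4-methoxy-2-(methoxymethoxy)-3-(3-methylbut-2-en-1-yl)phenoxy]triisopropylsilane | COCOc1c(O[Si](C(C)C)(C(C)C)C(C)C)ccc(OC)c1CC=C(C)C
F11 | step 5 | 6-bromo-4-methoxy-2-(methoxymethoxy)-3-(3-methylbut-2-en-1-yl)phenol | COCOc1c(O)c(Br)cc(OC)c1CC=C(C)C
F12 | step 5 | [6-bromo-4-methoxy-2-(methoxymethoxy)-3-(3-methylbut-2-en-1-yl)phenoxy]trimethylsilane | COCOc1c(O[Si](C)(C)C)c(Br)cc(OC)c1CC=C(C)C
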